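**Constants first.** The constants of these steps are hidden, but maple and oak, charged alike, can be compared without them.

| flask | starting material | partner | free catalyst | remark | time |
|---|---|---|---|---|---|
| maple | 0.050 M | 0.050 M | 8.4 mM | run made earlier |  |
| oak | 0.050 M | 0.050 M | 13 mM | run made earlier |  |
| cedar | 0.10 M | 0.050 M | 6 mM | run made earlier |  |
| flask | 0.050 M | 0.0500 M | 6.0 mM |  | 10 h |

| run | time / h | product / % | starting material / % |
|---|---|---|---|
| maple | 1.00 | 1.5 | 97.2 |
| maple | 3.00 | 10.2 | 88.2 |
| maple | 5.00 | 16.8 | 82.1 |
| maple | 8.00 | 24.8 | 74.2 |
| oak | 1.00 | 2.8 | 95.8 |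
| oak | 3.00 | 14.5 | 84.6 |
| oak | 5.00 | 23.3 | 75.4 |
| oak | 8.00 | 33.2 | 65.5 |
| cedar | 2.00 | 2.3 | 96.7 |
| cedar | 4.00 | 6.5 | 93.6 |
| cedar | 6.00 | 9.3 | 90.9 |
| cedar | 8.00 | 11.2 | 88.3 |

(each reading ± 0.3 percentage points)

* how much product the flask holds at 10 h, in percent of the starting material charged
* how much starting material the flask holds at 10 h, in percent of the starting material charged
* concentration of partner at 10 h, in M



**Bench rule.** At equal charges a chemist counts catalyst-hours, free catalyst charged times time, and expects conversion to follow them. Maple's last reading gives 0.330 for the reach, product divided by the part of the charge not turned into product. The rule scales reach with catalyst-hours. Oak's last reading has 1.51 times maple's reach on 1.55 times its catalyst-hours.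

**The border.** The ratio of starting material to partner is 1.00 in maple and 2.00 in cedar. Cedar's last reading has a reach of 0.126, less than the 0.236 the rule gives, so the rule does not carry over to cedar's charge. The flask has 1.00, maple's ratio.

**The reckoning.** The flask has 0.893 of maple's catalyst-hours, so its reach is 0.294 and its product 22.7 %. Maple's last readings fall short of the charge by 1 percentage point, and that gap, taken over to the flask as an estimate, gives 76.3 % starting material. One partner per product leaves 0.0386 M partner, counting no other loss.

**The flask.** The forecast reads 23 % product, 75.7 % starting material and 0.0383 M partner, "assuming it is consumed 1:1". The flask holds 22.7 % product, 76.9 % starting material and 0.0115 M partner.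

    partner + free catalyst → catalyst intermediate A (k = 0.00350 M⁻¹ s⁻¹)
    catalyst intermediate A ⇌ by-product + catalyst intermediate B (K = 0.00530 M, k = 5.30 × 10⁻⁴ s⁻¹)
    starting material + catalyst intermediate B ⇌ catalyst intermediate C (K = 15.0 M⁻¹, k = 1.30 M⁻¹ s⁻¹)
    catalyst intermediate C → free catalyst + product (k = 9.90 × 10⁻⁴ s⁻¹)
    partner → decomposed reagent (k = 2.70 × 10⁻⁵ s⁻¹)

**Partner's path.** At 10.0 h the flask's partner goes to decomposed reagent 1.8 times as fast as to catalyst intermediate A. By then the flask holds 0.0254 M decomposed reagent, more than its 0.0119 M by-product, and the flask's partner keeps 23 % of its charge against 77 % for starting material. The flask's product gives a reach of 0.294 against the 0.294 reckoned. For the neighbour flask with 0.024 M free catalyst, maple's reach scales to 1.18, or 54.1 % product, and that flask holds 51.7 %.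

The earlier runs and the new flask are simulated with constants of no real substance, and the scatter is random.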